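A curve of target against time has a slope, and that slope is the rate. The step that makes target takes one electrophile and one nucleophile, so the slope goes as a rate constant times the electrophile present times the nucleophile able to react.

| flask | electrophile | nucleophile | free base | remark | time |
|---|---|---|---|---|---|
| oak | 0.41 M | 0.451 M | 0.063 M | run made earlier |  |
| elm | 0.41 M | 0.451 M | 0.18 M | run made earlier |  |
| alder | 0.41 M | 0.451 M | 0.79 M | run made earlier |  |
| Saturday's | 0.41 M | 0.451 M | 0.0500 M |  | 40 h |
| Friday's | 0.41 M | 0.451 M | 0.100 M |  | 40 h |
| Tuesday's | 0.41 M | 0.451 M | 0.200 M |  | 40 h |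
| Monday's | 0.41 M | 0.451 M | 0.400 M |  | 40 h |
| Sunday's | 0.41 M | 0.451 M | 0.800 M |  | 40 h |

| run | time / h | target / % | electrophile / % |
|---|---|---|---|
| oak | 2.50 | 5.1 | 95.5 |
| oak | 4.00 | 7.8 | 92.6 |
| oak | 8.00 | 12.7 | 87.4 |
| oak | 15.0 | 19.2 | 81.1 |
| oak | 30.0 | 26.5 | 73.8 |
| elm | 6.00 | 10.5 | 89.4 |
| elm | 12.0 | 17.1 | 83.2 |
| elm | 15.0 | 18.8 | 81.1 |
| elm | 25.0 | 24.0 | 75.3 |
| elm | 30.0 | 26.4 | 73.5 |
| alder | 2.50 | 4.8 | 94.7 |
| alder | 8.00 | 12.9 | 87.3 |
| alder | 12.0 | 17.1 | 83.2 |
| alder | 20.0 | 21.8 | 77.5 |
| alder | 30.0 | 26.7 | 73.1 |

(each reading ± 0.3 percentage points)

- the earlier runs were read with a standard deviation of 0.3 percentage points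
- "hardly changes" means that all values lie within two and a half points (for a concentration: within two and a half percent of the largest)

- amount of target at the end, in percent of the electrophile charged for Saturday's, Friday's, Tuesday's, Monday's, Sunday's, in this order
- how that number moves from the first to the last of them (rises, then falls / hardly changes / falls all the way / falls, then rises / rises all the way)

The earlier runs lie together. At 30.0 h, oak, elm and alder read 26.5%, 26.4% and 26.7%, although alder holds 12.5 times oak's free base. Saturday's 0.0500 M lies a little below oak's charge and Sunday's 0.800 M a little above alder's, so we carry one curve, oak's, across the row.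

On the charge the electrophile is the limiting reagent. If we divide the last slope by the first, the rate constant drops out, and dividing again by the electrophile ratio leaves the nucleophile:

slope, last stretch over first: 0.239

electrophile, last stretch over first: 0.792

ratio of the two: 30.1%

We call this reading the working share of the nucleophile: the part of what drove oak's first stretch that still drives its last. Target has used 24.1% of oak's charged nucleophile by 30.0 h, which does not account for that loss.

Our own reckoning lets the share keep falling as it has, and holds the electrophile at its 30.0 h reading:

halving time of the share: 12.3 h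

share in the middle of the stretch to 40 h: 14.9%

target gained in that stretch: 2.3 percentage points

target at the end: 28.8%

The forecast gives 30.5% at each point, shape hardly changes, holding that “free base therefore has no visible effect on rate or extent”. We agree on the shape, but its figure stands above ours.

The flasks give 29.1%, 29.1%, 29.1%, 29.1% and 29.1%: hardly changes. The forecast holds.

    acid set free + free base ⇌ salt of the base (K = 2.70 L mol⁻¹, k = 0.0162 L mol⁻¹ min⁻¹)
    electrophile + nucleophile → acid set free + target (k = 8.43 × 10⁻⁴ L mol⁻¹ min⁻¹)
    2 nucleophile → self-condensation product (k = 8.12 × 10⁻⁴ L mol⁻¹ min⁻¹)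
    nucleophile + acid set free ⇌ protonated nucleophile, settled at all times (K = 6250 L mol⁻¹)

Saturday's second half, from 22.1% of target at 20.0 h to 29.1% at 40.0 h, gives a working share of 22.4%, measured against oak's first stretch. That share lies between the 30.2% and the 13.7% of its charge that Saturday's holds as unbound nucleophile at those two times. The passing of two nucleophile into self-condensation product and the hour of the reading together are part of why Saturday's stands at 29.1%: without that step it gives 39.1%, and read at 400 h it gives 37.8%.

The numbers in the tables are calculated with constants of no real substance.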